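**Strategy.** Everything rests on cutting ring C of the flavone at C4a–C4, C4–C3 and O1–C2. One palladium-catalysed operation joins an ortho-iodophenol, carbon monoxide and phenylacetylene to an aroyl alkyne and closes the pyranone by 6-endo attack of the phenol oxygen. The precursor is a 2-iodophenol that already holds the (S)-N-methylpiperidine, set by sulfinimine chemistry, between two benzyloxy groups. Because the oxygens on future C5 and C7, which flank C6, carry the same group, the two ring A carbons ortho to the phenol (future C4a and C8) are equivalent, so iodination and annulation cannot give a 6/8 isomer pair; the C4 carbonyl later tells O5 from O7.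

Key step: step 8

Remark: the piperidine carbon of the target is (S) (N > aryl > CH2 > H), and the (R) sulfinamide is the enantiomer that sets it under chelation control; N-methoxy-N-methyl-3-phenylprop-2-ynamide, used only in a fallback, is taken as a purchased reagent.

**Step 1**
Reactants: 1 3,5-bis(benzyloxy)phenol
Product: 3 2,6-bis(benzyloxy)-4-hydroxybenzaldehyde, via iminium chloride 2 (not isolated)
Conditions: POCl3, DMF, 0 °C → rt; then H2O, rt
Reagents that add atoms: N,N-dimethylformamide CN(C)C=O; water O
Why: Vilsmeier–Haack formylation of a 3,5-dialkoxyphenol should go mainly para to the free hydroxyl, at the carbon between the two benzyloxy groups, and the less polar, internally hydrogen-bonded ortho isomer is to be removed by crystallisation.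

**Step 2**
Reactants: 3 2,6-bis(benzyloxy)-4-hydroxybenzaldehyde
Product: 4 2,6-bis(benzyloxy)-4-[(triisopropylsilyl)oxy]benzaldehyde
Conditions: TIPSCl, imidazole, DMF, rt
Reagents that add atoms: chlorotriisopropylsilane CC(C)[Si](Cl)(C(C)C)C(C)C
Why: O-silylation of the only free phenol, with the bulky triisopropylsilyl group chosen because a silyl ether para to an aldehyde or imine is easily attacked at silicon and must survive ethoxide, a Grignard reagent and an amide base in steps 3 and 4.

**Step 3**
Reactants: 4 2,6-bis(benzyloxy)-4-[(triisopropylsilyl)oxy]benzaldehyde; 5 (R)-tert-butanesulfinamide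
Product: 6 (R)-N-[(E)-{2,6-bis(benzyloxy)-4-[(triisopropylsilyl)oxy]phenyl}methylidene]-2-methylpropane-2-sulfinamide
Conditions: Ti(OEt)4, THF, 65 °C
Reagents that add atoms: none
Why: Condensation of an aldehyde with tert-butanesulfinamide, in which Ti(OEt)4 acts as Lewis acid and water scavenger for this electron-rich, doubly ortho-substituted aldehyde and the E imine forms for steric reasons.

**Step 4**
Reactants: 6 the (R,E)-N-sulfinyl aldimine; 7 1-bromo-4-chlorobutane
Product: 10 (2S)-2-{2,6-bis(benzyloxy)-4-[(triisopropylsilyl)oxy]phenyl}-1-[(R)-tert-butylsulfinyl]piperidine, via 4-chlorobutylmagnesium bromide 8 (not isolated), via chloro sulfinamide 9 (not isolated)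
Conditions: 7, Mg, Et2O, rt; then 6, toluene, −78 → −20 °C; then KN(SiMe3)2, THF, −20 °C → rt
Reagents that add atoms: none
Why: Auxiliary-controlled Grignard addition to an N-tert-butanesulfinyl aldimine in a non-coordinating solvent should pass through the six-membered chair transition state with magnesium on the sulfinyl oxygen, which delivers the chain to the Si face of the (R)-sulfinyl E-imine and sets the carbon as (S), after which the potassium sulfinamide closes the piperidine by 6-exo-tet displacement of the primary chloride; the minor diastereomer is to be removed at this stage.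

**Step 5**
Reactants: 10 the N-sulfinyl piperidine
Product: 12 (2S)-2-{2,6-bis(benzyloxy)-4-[(triisopropylsilyl)oxy]phenyl}-1-methylpiperidine, via piperidine hydrochloride 11 (not isolated)
Conditions: HCl (4 M in dioxane), MeOH, 0 °C; evaporate; then Et3N, aq. HCHO, NaBH(OAc)3, ClCH2CH2Cl, rt
Reagents that add atoms: formaldehyde C=O
Why: Acid methanolysis of the S–N bond is fast at 0 °C and spares silyl and benzyl ethers, and reductive amination with formaldehyde methylates nitrogen once without the quaternisation that an alkyl halide would risk, while the still-silylated phenol keeps the electron-rich ring from a Mannich reaction.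

**Step 6**
Reactants: 12 the N-methylpiperidine silyl ether
Product: 13 3,5-bis(benzyloxy)-4-[(2S)-1-methylpiperidin-2-yl]phenol
Conditions: Bu4NF, AcOH, THF, 0 °C → rt
Reagents that add atoms: none
Why: Fluoride-mediated cleavage of an aryl silyl ether, buffered with acetic acid so that no free phenoxide para to the benzylic amine is left standing in base.

**Step 7**
Reactants: 13 3,5-bis(benzyloxy)-4-[(2S)-1-methylpiperidin-2-yl]phenol
Product: 14 3,5-bis(benzyloxy)-2-iodo-4-[(2S)-1-methylpiperidin-2-yl]phenol
Conditions: NIS (1.0 equiv), TFA (1.1 equiv), MeCN, −30 → 0 °C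
Reagents that add atoms: N-iodosuccinimide O=C1CCC(=O)N1I
Why: Electrophilic aromatic iodination of a phloroglucinol-type phenol is fast at low temperature and can give only one mono-iodide because both carbons ortho to the hydroxyl are equivalent, one equivalent of reagent limits di-iodination, and protonation keeps the amine from N-iodination and from assisting ipso attack at the carbon that carries it.

**Step 8**
Reactants: 14 3,5-bis(benzyloxy)-2-iodo-4-[(2S)-1-methylpiperidin-2-yl]phenol; 15 carbon monoxide; 16 phenylacetylene
Product: 19 5,7-bis(benzyloxy)-6-[(2S)-1-methylpiperidin-2-yl]-2-phenyl-4H-chromen-4-one, via ynone 17 (not isolated), via enaminone 18 (not isolated)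
Conditions: PdCl2(PPh3)2 (5 mol %), CO (10 bar), Et2NH, 60 °C
Reagents that add atoms: none
Why: PdCl2(PPh3)2 is reduced in the flask to zerovalent palladium, which inserts into the C–I bond; CO insertion gives an aroylpalladium iodide that couples with the amine-deprotonated alkyne to form C4a–C4 and C4–C3 in ynone 17, diethylamine adds to 17 to give enaminone 18, and the phenol oxygen then attacks C2 with loss of diethylamine to form O1–C2. The closest known reaction type is the copper-free carbonylative Sonogashira coupling–cyclisation of ortho-iodophenols with terminal alkynes to flavones in a secondary amine. Ring C closes in the 6-endo mode at the β-carbon by addition–elimination on the enaminone, and the enaminone is what diverts the phenol from the 5-exo closure that would give an aurone. No stereocentre is formed; the (S) centre of the piperidine is a spectator and is kept at moderate temperature in a weakly basic medium, because a para-hydroxybenzylic amine could open reversibly to a quinone methide on harder heating. The step needs carbonylative rather than direct alkynylation, which CO pressure, the absence of copper and fast CO insertion into an electron-rich arylpalladium favour, and it needs a single annulation site, which the substrate fixes because iodine sits beside the only free hydroxyl while both oxygens flanking the piperidine-bearing carbon are benzylated.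

**Step 9**
Reactants: 19 5,7-bis(benzyloxy)-6-[(2S)-1-methylpiperidin-2-yl]-2-phenyl-4H-chromen-4-one
Product: 20 7-(benzyloxy)-5-hydroxy-6-[(2S)-1-methylpiperidin-2-yl]-2-phenyl-4H-chromen-4-one
Conditions: BCl3 (2.5 equiv), CH2Cl2, −78 °C; then MeOH; aq. NaHCO3
Reagents that add atoms: none
Why: Chelation-controlled Lewis acid dealkylation, in which BCl3 (one equivalent is taken up by the amine) binds between the C4 carbonyl and the peri O5 so that chloride removes only the 5-O-benzyl group at low temperature, while the 7-O-benzyl ether cannot chelate and should stay.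

**Step 10**
Reactants: 20 7-(benzyloxy)-5-hydroxy-6-[(2S)-1-methylpiperidin-2-yl]-2-phenyl-4H-chromen-4-one
Product: 21 7-(benzyloxy)-5-methoxy-6-[(2S)-1-methylpiperidin-2-yl]-2-phenyl-4H-chromen-4-one
Conditions: MeOH, PPh3, DIAD (excess of each), THF, 0 °C → rt
Reagents that add atoms: methanol CO
Why: Mitsunobu etherification methylates the only acidic group under neutral conditions at room temperature, so the tertiary amine is not quaternised as it would be by methyl iodide or dimethyl sulfate and the benzylic centre is not heated with base; an excess of reagents is planned because the hydrogen-bonded 5-hydroxyl is a weak pronucleophile.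

**Step 11**
Reactants: 21 7-(benzyloxy)-5-methoxy-6-[(2S)-1-methylpiperidin-2-yl]-2-phenyl-4H-chromen-4-one
Product: 22 7-hydroxy-5-methoxy-6-[(2S)-1-methylpiperidin-2-yl]-2-phenyl-4H-chromen-4-one
Conditions: H2 (1 atm), 10% Pd on carbon, AcOH, MeOH–EtOAc, rt
Reagents that add atoms: none
Why: Catalytic hydrogenolysis of an aryl benzyl ether is fast at atmospheric pressure, acetic acid protonates the amine that would otherwise slow the catalyst, and stopping at full conversion should leave the flavone C2=C3 bond and the benzylic C–N bond untouched.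

**Compound list**

1 | 3,5-bis(benzyloxy)phenol | Oc1cc(OCc2ccccc2)cc(OCc2ccccc2)c1 | starting material
2 | N-{[2,6-bis(benzyloxy)-4-hydroxyphenyl]methylidene}-N-methylmethanaminium chloride | C[N+](C)=Cc1c(OCc2ccccc2)cc(O)cc1OCc1ccccc1.[Cl-] | intermediate
3 | 2,6-bis(benzyloxy)-4-hydroxybenzaldehyde | O=Cc1c(OCc2ccccc2)cc(O)cc1OCc1ccccc1 | intermediate
4 | 2,6-bis(benzyloxy)-4-[(triisopropylsilyl)oxy]benzaldehyde | O=Cc1c(OCc2ccccc2)cc(O[Si](C(C)C)(C(C)C)C(C)C)cc1OCc1ccccc1 | intermediate
5 | (R)-tert-butanesulfinamide, (R)-2-methylpropane-2-sulfinamide | CC(C)(C)[S@@](=O)N | starting material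
6 | (R)-N-[(E)-{2,6-bis(benzyloxy)-4-[(triisopropylsilyl)oxy]phenyl}methylidene]-2-methylpropane-2-sulfinamide | CC(C)(C)[S@@](=O)/N=C/c1c(OCc2ccccc2)cc(O[Si](C(C)C)(C(C)C)C(C)C)cc1OCc1ccccc1 | intermediate
7 | 1-bromo-4-chlorobutane | ClCCCCBr | starting material
8 | 4-chlorobutylmagnesium bromide | ClCCCC[Mg]Br | intermediate
9 | (R)-N-[(1S)-1-{2,6-bis(benzyloxy)-4-[(triisopropylsilyl)oxy]phenyl}-5-chloropentyl]-2-methylpropane-2-sulfinamide, present in the flask as its N-magnesium salt | CC(C)(C)[S@@](=O)N[C@@H](CCCCCl)c1c(OCc2ccccc2)cc(O[Si](C(C)C)(C(C)C)C(C)C)cc1OCc1ccccc1 | intermediate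
10 | (2S)-2-{2,6-bis(benzyloxy)-4-[(triisopropylsilyl)oxy]phenyl}-1-[(R)-tert-butylsulfinyl]piperidine | CC(C)(C)[S@@](=O)N1CCCC[C@H]1c1c(OCc2ccccc2)cc(O[Si](C(C)C)(C(C)C)C(C)C)cc1OCc1ccccc1 | intermediate
11 | (2S)-2-{2,6-bis(benzyloxy)-4-[(triisopropylsilyl)oxy]phenyl}piperidine hydrochloride | Cl.N1CCCC[C@H]1c1c(OCc2ccccc2)cc(O[Si](C(C)C)(C(C)C)C(C)C)cc1OCc1ccccc1 | intermediate
12 | (2S)-2-{2,6-bis(benzyloxy)-4-[(triisopropylsilyl)oxy]phenyl}-1-methylpiperidine | CN1CCCC[C@H]1c1c(OCc2ccccc2)cc(O[Si](C(C)C)(C(C)C)C(C)C)cc1OCc1ccccc1 | intermediate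
13 | 3,5-bis(benzyloxy)-4-[(2S)-1-methylpiperidin-2-yl]phenol | Oc1cc(OCc2ccccc2)c([C@@H]2CCCCN2C)c(OCc2ccccc2)c1 | intermediate
14 | 3,5-bis(benzyloxy)-2-iodo-4-[(2S)-1-methylpiperidin-2-yl]phenol | Oc1cc(OCc2ccccc2)c([C@@H]3CCCCN3C)c(OCc4ccccc4)c1I | intermediate
15 | carbon monoxide | [C-]#[O+] | starting material
16 | phenylacetylene | C#Cc1ccccc1 | starting material
17 | 1-{4,6-bis(benzyloxy)-2-hydroxy-5-[(2S)-1-methylpiperidin-2-yl]phenyl}-3-phenylprop-2-yn-1-one | O=C(C#Cc1ccccc1)c1c(O)cc(OCc2ccccc2)c([C@@H]2CCCCN2C)c1OCc1ccccc1 | intermediate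
18 | (2E)-1-{4,6-bis(benzyloxy)-2-hydroxy-5-[(2S)-1-methylpiperidin-2-yl]phenyl}-3-(diethylamino)-3-phenylprop-2-en-1-one | CCN(CC)/C(=C/C(=O)c1c(O)cc(OCc2ccccc2)c([C@@H]2CCCCN2C)c1OCc1ccccc1)c1ccccc1 | intermediate
19 | 5,7-bis(benzyloxy)-6-[(2S)-1-methylpiperidin-2-yl]-2-phenyl-4H-chromen-4-one | O=c1cc(-c2ccccc2)oc2cc(OCc3ccccc3)c([C@@H]4CCCCN4C)c(OCc5ccccc5)c12 | intermediate
20 | 7-(benzyloxy)-5-hydroxy-6-[(2S)-1-methylpiperidin-2-yl]-2-phenyl-4H-chromen-4-one | O=c1cc(-c2ccccc2)oc2cc(OCc3ccccc3)c([C@@H]3CCCCN3C)c(O)c12 | intermediate
21 | 7-(benzyloxy)-5-methoxy-6-[(2S)-1-methylpiperidin-2-yl]-2-phenyl-4H-chromen-4-one | COc1c([C@@H]2CCCCN2C)c(OCc2ccccc2)cc2oc(-c3ccccc3)cc(=O)c12 | intermediate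
22 | 7-hydroxy-5-methoxy-6-[(2S)-1-methylpiperidin-2-yl]-2-phenyl-4H-chromen-4-one | COc1c([C@@H]2CCCCN2C)c(O)cc2oc(-c3ccccc3)cc(=O)c12 | target

**Totals.** Total step count: 11. Longest linear sequence: 11 steps (1 → 22); 5, 7, 15 and 16 enter along the way.

**Steps most likely to fail**

Step 8. Oxidative addition into the electron-rich C–I bond with two ortho substituents may be slow. Alkynylation may also outrun CO insertion, which would end in a 2-phenylbenzofuran, and long heating could erode the configuration at the piperidine carbon. The fallback replaces catalytic carbonylation by a stoichiometric acylation. Starting from 14, deprotonation of the phenol with MeMgCl and iodine–magnesium exchange with i-PrMgCl·LiCl in THF at −20 °C would give the doubly magnesiated phenoxide F1. Its aryl–magnesium bond would be acylated by N-methoxy-N-methyl-3-phenylprop-2-ynamide to give, after aqueous work-up, ynone 17 as an isolated compound. Stirring 17 with Et2NH in EtOH at room temperature would close ring C through 18 and rejoin the route at 19.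

Step 10. Proton transfer from the internally hydrogen-bonded, ortho-hindered 5-hydroxyl to the Mitsunobu betaine may be too slow. The reagent pair would then be consumed by N-methylation of the hydrazide and the phenol would be left unchanged. The fallback masks nitrogen so that a classical alkylation can be used. Starting from 20, BH3·SMe2 (1 equiv, THF, −20 °C) would give amine–borane F2, formed as a mixture of epimers at nitrogen. MeI with Cs2CO3 in DMF would then methylate the phenoxide to give O-methylated amine–borane F3. The conditions of step 11 (H2, 10% Pd on carbon, MeOH) would remove the benzyl group and, by palladium-catalysed methanolysis, the borane, so the fallback rejoins at 22.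

Step 4. Coordination of magnesium by the two ortho benzyloxy groups may compete with the sulfinyl-oxygen chelate and lower or reverse the facial selectivity. β-Hydride transfer from the Grignard reagent may reduce the hindered imine, and ring closure of the hindered sulfinamide anion may stall. The fallback is a racemic assembly without auxiliary, followed by separation of enantiomers. Starting from 4, LiN(SiMe3)2 in THF at 0 °C would give N-(trimethylsilyl)imine F4. Addition of Grignard reagent 8 and aqueous work-up would give racemic amino chloride F5, and K2CO3 with catalytic NaI in MeCN at 60 °C would close racemic piperidine F6. Preparative chromatography on a chiral stationary phase would deliver the (S) enantiomer, which as its hydrochloride is 11 and re-enters at the methylation stage of step 5.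

**Further compounds**

F1 | step 8 | chloromagnesium 3,5-bis(benzyloxy)-2-(chloromagnesio)-4-[(2S)-1-methylpiperidin-2-yl]phenolate | Cl[Mg]Oc1cc(OCc2ccccc2)c([C@@H]2CCCCN2C)c(OCc2ccccc2)c1[Mg]Cl
F2 | step 10 | N-borane adduct of 7-(benzyloxy)-5-hydroxy-6-[(2S)-1-methylpiperidin-2-yl]-2-phenyl-4H-chromen-4-one | [BH3-][N+]1(C)CCCC[C@H]1c1c(O)c2c(=O)cc(-c3ccccc3)oc2cc1OCc1ccccc1
F3 | step 10 | N-borane adduct of 7-(benzyloxy)-5-methoxy-6-[(2S)-1-methylpiperidin-2-yl]-2-phenyl-4H-chromen-4-one | [BH3-][N+]1(C)CCCC[C@H]1c1c(OC)c2c(=O)cc(-c3ccccc3)oc2cc1OCc1ccccc1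
F4 | step 4 | (E)-1-{2,6-bis(benzyloxy)-4-[(triisopropylsilyl)oxy]phenyl}-N-(trimethylsilyl)methanimine | C[Si](C)(C)/N=C/c1c(OCc2ccccc2)cc(O[Si](C(C)C)(C(C)C)C(C)C)cc1OCc1ccccc1
F5 | step 4 | rac-1-{2,6-bis(benzyloxy)-4-[(triisopropylsilyl)oxy]phenyl}-5-chloropentan-1-amine | NC(CCCCCl)c1c(OCc2ccccc2)cc(O[Si](C(C)C)(C(C)C)C(C)C)cc1OCc1ccccc1
F6 | step 4 | rac-2-{2,6-bis(benzyloxy)-4-[(triisopropylsilyl)oxy]phenyl}piperidine | N1CCCCC1c1c(OCc2ccccc2)cc(O[Si](C(C)C)(C(C)C)C(C)C)cc1OCc1ccccc1
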